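**Plan**

Labels: ring A is the enal arene (O3 meta, O4 para to the side chain); ring B is its dioxane (C7 aryl-bearing, C8, C9 = CH2OH); ring C is the central arene (C1' on C7, oxygens O3' and O4'); ring D is the second dioxane (C7'' aryl-bearing, C8'', C9''); ring E is the catechol.
Retrosynthesis cuts the enal C=C (Wittig), then C3'–O and O4'–C7'' of ring D (aryl bromide etherification, epoxide opening), then O3–C7 of ring B (quinone methide closure), then O4–C8 (Mitsunobu).
Enabling feature: ring C with C7–C8–C9 is the carbon skeleton of tyrosine, so C7 is a benzylic CH2 para to the free O4'–H and can be oxidised to a para-quinone methide. C8, next to it, carries ring A with O3–H placed for six-membered closure.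
Forward order: ring C (from tyrosine, brominated at C3') is joined to ring A through O4–C8, ring B closes, the ring E epoxy alcohol is attached at O4', ring D closes at C3', then chain extension and deprotection.
Stereochemistry: C8 comes from L-tyrosine (retention on diazotisation, one Mitsunobu inversion); C7 settles trans to C8 in the reversible closure; C7''/C8'' come from a Sharpless epoxidation, with inversion at C7'' on opening and retention at C8'', which gives cis ring D.

Key step: step 7

**Route**

Step 1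
Reactants: 1 L-tyrosine
Product: 2 3-bromo-L-tyrosine
Conditions: DMSO (1.2 equiv), 48% aq. HBr, AcOH, 65 °C; neutralise to pH 6
Reagents that add atoms: hydrogen bromide, Br
Why: Electrophilic aromatic bromination by bromine generated in the flask from HBr and DMSO occurs ortho to the phenol, where the two activated positions are equivalent, so one monobromide should form while the protonated amino acid stereocentre is untouched.

Step 2
Reactants: 2 3-bromo-L-tyrosine
Product: 5 (S)-3-(3-bromo-4-hydroxyphenyl)-2-hydroxypropanoic acid, via diazonium carboxylate 3 (not isolated), via α-lactone 4 (not isolated)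
Conditions: NaNO2 (1.5 equiv), 1 M aq. H2SO4, 0 °C to rt
Reagents that add atoms: water, O
Why: Diazotisation of the α-amino acid gives 3, whose neighbouring carboxylate displaces N2 with inversion to give 4, and water opens 4 with a second inversion, so the hydroxy acid should keep the S configuration (net retention).

Step 3
Reactants: 5 (S)-3-(3-bromo-4-hydroxyphenyl)-2-hydroxypropanoic acid
Product: 6 (S)-3-(3-bromo-4-hydroxyphenyl)propane-1,2-diol
Conditions: BH3·THF (4 equiv), THF, 0 °C to rt; MeOH quench
Reagents that add atoms: none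
Why: Borane reduction of a carboxylic acid is chemoselective, leaves the aryl bromide alone and does not touch the stereocentre.

Step 4
Reactants: 6 (S)-3-(3-bromo-4-hydroxyphenyl)propane-1,2-diol
Product: 7 (S)-1-[3-bromo-4-(tert-butyldimethylsilyloxy)phenyl]-3-(tert-butyldimethylsilyloxy)propan-2-ol
Conditions: TBSCl (2.1 equiv), imidazole (4.4 equiv), DMF, 0 °C
Reagents that add atoms: tert-butyldimethylsilyl chloride, CC(C)(C)[Si](C)(C)Cl
Why: Silylation with TBSCl/imidazole is sterically controlled, so the phenol and the primary alcohol should be capped while the secondary carbinol stays free for the next step.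

Step 5
Reactants: 7 (S)-1-[3-bromo-4-(tert-butyldimethylsilyloxy)phenyl]-3-(tert-butyldimethylsilyloxy)propan-2-ol; 8 3,4-dihydroxybenzaldehyde
Product: 9 (R)-4-{[1-[3-bromo-4-(tert-butyldimethylsilyloxy)phenyl]-3-(tert-butyldimethylsilyloxy)propan-2-yl]oxy}-3-hydroxybenzaldehyde
Conditions: 8 (1.5 equiv), PPh3 (1.3 equiv), DIAD (1.3 equiv), THF, 0 °C to rt
Reagents that add atoms: none
Why: Mitsunobu etherification displaces the activated secondary alcohol in an SN2 reaction with inversion (S to R at C8) by the 4-hydroxyl of 8, which is the more acidic phenol (para to the formyl group) and therefore the one that reacts, leaving O3–H free.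

Step 6
Reactants: 9 bis-silyl aryl ether
Product: 10 (R)-4-{[1-(3-bromo-4-hydroxyphenyl)-3-hydroxypropan-2-yl]oxy}-3-hydroxybenzaldehyde
Conditions: TBAF (2.5 equiv), AcOH (2.5 equiv), THF, 0 °C to rt
Reagents that add atoms: none
Why: Fluoride-induced desilylation cleaves both the aryl and the primary alkyl silyl ether (strong Si–F bond), and the acetic acid buffer protects the phenol/aldehyde system from base-induced side reactions.

Step 7
Reactants: 10 (R)-4-{[1-(3-bromo-4-hydroxyphenyl)-3-hydroxypropan-2-yl]oxy}-3-hydroxybenzaldehyde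
Product: 12 (2S,3S)-3-(3-bromo-4-hydroxyphenyl)-2-(hydroxymethyl)-2,3-dihydro-1,4-benzodioxine-6-carbaldehyde (trans), via para-quinone methide 11 (not isolated)
Conditions: DDQ (1.05 equiv, added slowly), anhydrous 1,4-dioxane, 20 °C, dark
Reagents that add atoms: none
Why: DDQ takes the elements of hydride from C7, the benzylic CH2 para to O4'–H of the bromophenol ring C, to give 11, and O3–H of ring A adds to the exocyclic carbon in an intramolecular 1,6-conjugate addition that restores the aromaticity of ring C. The closest known reaction type is the DDQ or Ag2O dehydrogenation of 4-alkylphenols to para-quinone methides with intramolecular capture by a phenol, which is also the ring-forming event in biomimetic oxidative couplings to 1,4-benzodioxane neolignans. Ring B closes in the 6-exo-trig mode (O3 onto C7, the C7=C1' bond lying outside the new ring). The new stereocentre C7 is controlled by C8: the addition should pass through a half-chair with aryl and CH2OH both pseudo-equatorial, and because the para-hydroxyl stays free the closure is reversible through 11 (also under the mild base of step 11), so the thermodynamically preferred trans (7S,8S) isomer should prevail. The step needs oxidation of ring C in preference to ring A and to the product, which is secured by the formyl group deactivating ring A, by O3–H being the only nucleophile that can form a six-membered ring (C9–OH would give an oxetane), and by using only a slight excess of oxidant.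

Step 8
Reactants: 13 caffeic acid
Product: 14 allyl (E)-3-[3,4-bis(allyloxy)phenyl]prop-2-enoate
Conditions: allyl bromide (3.5 equiv), K2CO3 (4 equiv), DMF, 50 °C
Reagents that add atoms: allyl bromide, C=CCBr
Why: Williamson alkylation (SN2) of the two phenoxides and the carboxylate installs allyl groups that withstand base, hydride, the epoxidation and the copper coupling and come off at the end under neutral palladium catalysis.

Step 9
Reactants: 14 allyl (E)-3-[3,4-bis(allyloxy)phenyl]prop-2-enoate
Product: 15 (E)-3-[3,4-bis(allyloxy)phenyl]prop-2-en-1-ol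
Conditions: i-Bu2AlH (2.5 equiv), CH2Cl2, −78 °C; aq. KNaC4H4O6 (potassium sodium tartrate) work-up
Reagents that add atoms: none
Why: i-Bu2AlH reduces the conjugated ester by 1,2-addition to the allylic alcohol without touching the E-olefin or the allyl ethers.

Step 10
Reactants: 15 (E)-3-[3,4-bis(allyloxy)phenyl]prop-2-en-1-ol
Product: 16 [(2S,3S)-3-[3,4-bis(allyloxy)phenyl]oxiran-2-yl]methanol
Conditions: Ti(OiPr)4 (10 mol %), L-(+)-diisopropyl tartrate (12 mol %), t-BuOOH (2 equiv, anhydrous), 4 Å molecular sieves, CH2Cl2, −20 °C; aq. NaOH/NaCl work-up, used at once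
Reagents that add atoms: tert-butyl hydroperoxide, CC(C)(C)OO
Why: Sharpless asymmetric epoxidation: the titanium tartrate complex binds the allylic hydroxyl and delivers oxygen to one face of the E-olefin, L-(+)-tartrate giving the (2S,3S)-epoxy alcohol, while the allyl ether olefins, which lack a directing hydroxyl, are not epoxidised.

Step 11
Reactants: 12 trans-benzodioxane bromophenol; 16 (2S,3S)-epoxy alcohol
Product: 17 (2S,3S)-3-{4-[(1R,2S)-1-[3,4-bis(allyloxy)phenyl]-2,3-dihydroxypropoxy]-3-bromophenyl}-2-(hydroxymethyl)-2,3-dihydro-1,4-benzodioxine-6-carbaldehyde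
Conditions: 16 (1.3 equiv), Cs2CO3 (0.3 equiv), DMF, 60 °C
Reagents that add atoms: none
Why: The phenoxide of 12 opens the trans-3-aryl-2,3-epoxy alcohol in an SN2 reaction at the benzylic carbon (activated by the aryl group, whereas C2 is deactivated by the adjacent CH2OH), which inverts that centre (S to R at C7'') and leaves C8'' (S) untouched to give the erythro diol; alkylation of O4' also removes the free para-hydroxyl and so locks the trans configuration of ring B.

Step 12
Reactants: 17 triol
Product: 18 bis-TIPS ether of 17 at the two primary hydroxyls (C9 and C9''), C8''–OH free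
Conditions: TIPSCl (2.3 equiv), imidazole (5 equiv), DMF, rt
Reagents that add atoms: triisopropylsilyl chloride, CC(C)[Si](Cl)(C(C)C)C(C)C
Why: Silylation with the bulky TIPSCl should occur only at the two primary hydroxyls, leaving the hindered secondary C8''–OH free for ring closure, and TIPS is chosen because it resists O-to-O migration under the basic conditions that follow.

Step 13
Reactants: 18 bis-TIPS bromo alcohol
Product: 19 (2S,3S)-3-[(2R,3S)-2-[3,4-bis(allyloxy)phenyl]-3-(triisopropylsilyloxymethyl)-2,3-dihydro-1,4-benzodioxin-6-yl]-2-(triisopropylsilyloxymethyl)-2,3-dihydro-1,4-benzodioxine-6-carbaldehyde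
Conditions: CuI (20 mol %), 3,4,7,8-tetramethyl-1,10-phenanthroline (40 mol %), Cs2CO3 (2 equiv), toluene, 110 °C
Reagents that add atoms: none
Why: Intramolecular Ullmann-type etherification couples the copper alkoxide of C8''–OH with the neighbouring aryl bromide at C3' to close six-membered ring D, and since no bond to C8'' or C7'' is broken both centres are retained, which gives the cis (7''R,8''S) dioxane.

Step 14
Reactants: 19 bis-benzodioxane aldehyde
Product: 20 (E)-enal of 19, (2E)-3-[(2S,3S)-3-[(2R,3S)-2-[3,4-bis(allyloxy)phenyl]-3-(triisopropylsilyloxymethyl)-2,3-dihydro-1,4-benzodioxin-6-yl]-2-(triisopropylsilyloxymethyl)-2,3-dihydro-1,4-benzodioxin-6-yl]prop-2-enal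
Conditions: Ph3P=CHCHO (1.5 equiv), toluene, 90 °C
Reagents that add atoms: (triphenylphosphoranylidene)acetaldehyde, O=CC=P(c1ccccc1)(c1ccccc1)c1ccccc1
Why: Wittig reaction of the aryl aldehyde with the formyl-stabilised ylide should give the enal with E geometry, the normal outcome for stabilised ylides.

Step 15
Reactants: 20 bis-TIPS enal
Product: 21 (2E)-3-[(2S,3S)-3-[(2R,3S)-2-[3,4-bis(allyloxy)phenyl]-3-(hydroxymethyl)-2,3-dihydro-1,4-benzodioxin-6-yl]-2-(hydroxymethyl)-2,3-dihydro-1,4-benzodioxin-6-yl]prop-2-enal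
Conditions: TBAF (2.5 equiv), AcOH (2.5 equiv), THF, 0 °C to rt
Reagents that add atoms: none
Why: Buffered fluoride desilylation removes the two primary TIPS ethers; the enal should tolerate it and, with the catechol still allylated, ring D has no free para-hydroxyl through which it could epimerise.

Step 16
Reactants: 21 bis-allyl ether diol
Product: 22 CNP0302404.1, (2E)-3-[(2S,3S)-3-[(2R,3S)-2-(3,4-dihydroxyphenyl)-3-(hydroxymethyl)-2,3-dihydro-1,4-benzodioxin-6-yl]-2-(hydroxymethyl)-2,3-dihydro-1,4-benzodioxin-6-yl]prop-2-enal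
Conditions: Pd(PPh3)4 (5 mol %), N-methylaniline (6 equiv), degassed THF, rt
Reagents that add atoms: none
Why: Tsuji–Trost-type deallylation: zerovalent palladium ionises the aryl allyl ethers to π-allylpalladium species that are captured by the weakly basic N-methylaniline, so the catechol is released under neutral conditions that should leave the enal and the acid- and base-sensitive cis ring D intact.

**Compound list**

1 | L-tyrosine, (2S)-2-amino-3-(4-hydroxyphenyl)propanoic acid | N[C@@H](Cc1ccc(O)cc1)C(=O)O | starting material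
2 | 3-bromo-L-tyrosine, (2S)-2-amino-3-(3-bromo-4-hydroxyphenyl)propanoic acid | N[C@@H](Cc1ccc(O)c(Br)c1)C(=O)O | intermediate
3 | diazonium carboxylate, (2S)-3-(3-bromo-4-hydroxyphenyl)-2-diazoniopropanoate (not isolated) | N#[N+][C@@H](Cc1ccc(O)c(Br)c1)C(=O)[O-] | intermediate
4 | α-lactone, (3R)-3-[(3-bromo-4-hydroxyphenyl)methyl]oxiran-2-one (not isolated) | O1[C@H](Cc2ccc(O)c(Br)c2)C1=O | intermediate
5 | (2S)-3-(3-bromo-4-hydroxyphenyl)-2-hydroxypropanoic acid | O[C@@H](Cc1ccc(O)c(Br)c1)C(=O)O | intermediate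
6 | (2S)-3-(3-bromo-4-hydroxyphenyl)propane-1,2-diol | OC[C@@H](O)Cc1ccc(O)c(Br)c1 | intermediate
7 | (2S)-1-[3-bromo-4-(tert-butyldimethylsilyloxy)phenyl]-3-(tert-butyldimethylsilyloxy)propan-2-ol | CC(C)(C)[Si](C)(C)OC[C@@H](O)Cc1ccc(O[Si](C)(C)C(C)(C)C)c(Br)c1 | intermediate
8 | 3,4-dihydroxybenzaldehyde | O=Cc1ccc(O)c(O)c1 | starting material
9 | 4-{[(2R)-1-[3-bromo-4-(tert-butyldimethylsilyloxy)phenyl]-3-(tert-butyldimethylsilyloxy)propan-2-yl]oxy}-3-hydroxybenzaldehyde | O=Cc1ccc(O[C@@H](CO[Si](C)(C)C(C)(C)C)Cc2ccc(O[Si](C)(C)C(C)(C)C)c(Br)c2)c(O)c1 | intermediate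
10 | 4-{[(2R)-1-(3-bromo-4-hydroxyphenyl)-3-hydroxypropan-2-yl]oxy}-3-hydroxybenzaldehyde | O=Cc1ccc(O[C@@H](CO)Cc2ccc(O)c(Br)c2)c(O)c1 | intermediate
11 | para-quinone methide, 4-{[(2R)-1-(3-bromo-4-oxocyclohexa-2,5-dien-1-ylidene)-3-hydroxypropan-2-yl]oxy}-3-hydroxybenzaldehyde (not isolated; exocyclic C=C geometry not defined) | O=Cc1ccc(O[C@@H](CO)C=C2C=CC(=O)C(Br)=C2)c(O)c1 | intermediate
12 | (2S,3S)-3-(3-bromo-4-hydroxyphenyl)-2-(hydroxymethyl)-2,3-dihydro-1,4-benzodioxine-6-carbaldehyde (trans ring B) | O=Cc1ccc2c(c1)O[C@@H](c1ccc(O)c(Br)c1)[C@H](CO)O2 | intermediate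
13 | caffeic acid, (2E)-3-(3,4-dihydroxyphenyl)prop-2-enoic acid | OC(=O)/C=C/c1ccc(O)c(O)c1 | starting material
14 | prop-2-en-1-yl (2E)-3-[3,4-bis(prop-2-en-1-yloxy)phenyl]prop-2-enoate | C=CCOC(=O)/C=C/c1ccc(OCC=C)c(OCC=C)c1 | intermediate
15 | (2E)-3-[3,4-bis(prop-2-en-1-yloxy)phenyl]prop-2-en-1-ol | OC/C=C/c1ccc(OCC=C)c(OCC=C)c1 | intermediate
16 | [(2S,3S)-3-[3,4-bis(prop-2-en-1-yloxy)phenyl]oxiran-2-yl]methanol | OC[C@@H]1O[C@H]1c1ccc(OCC=C)c(OCC=C)c1 | intermediate
17 | (2S,3S)-3-{4-[(1R,2S)-1-[3,4-bis(prop-2-en-1-yloxy)phenyl]-2,3-dihydroxypropoxy]-3-bromophenyl}-2-(hydroxymethyl)-2,3-dihydro-1,4-benzodioxine-6-carbaldehyde | O=Cc1ccc2c(c1)O[C@@H](c1ccc(O[C@H](c3ccc(OCC=C)c(OCC=C)c3)[C@@H](O)CO)c(Br)c1)[C@H](CO)O2 | intermediate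
18 | (2S,3S)-3-{4-[(1R,2S)-1-[3,4-bis(prop-2-en-1-yloxy)phenyl]-2-hydroxy-3-(triisopropylsilyloxy)propoxy]-3-bromophenyl}-2-(triisopropylsilyloxymethyl)-2,3-dihydro-1,4-benzodioxine-6-carbaldehyde | O=Cc1ccc2c(c1)O[C@@H](c1ccc(O[C@H](c3ccc(OCC=C)c(OCC=C)c3)[C@@H](O)CO[Si](C(C)C)(C(C)C)C(C)C)c(Br)c1)[C@H](CO[Si](C(C)C)(C(C)C)C(C)C)O2 | intermediate
19 | (2S,3S)-3-[(2R,3S)-2-[3,4-bis(prop-2-en-1-yloxy)phenyl]-3-(triisopropylsilyloxymethyl)-2,3-dihydro-1,4-benzodioxin-6-yl]-2-(triisopropylsilyloxymethyl)-2,3-dihydro-1,4-benzodioxine-6-carbaldehyde (cis ring D, trans ring B) | O=Cc1ccc2c(c1)O[C@@H](c1ccc3c(c1)O[C@@H](CO[Si](C(C)C)(C(C)C)C(C)C)[C@@H](c1ccc(OCC=C)c(OCC=C)c1)O3)[C@H](CO[Si](C(C)C)(C(C)C)C(C)C)O2 | intermediate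
20 | (2E)-3-[(2S,3S)-3-[(2R,3S)-2-[3,4-bis(prop-2-en-1-yloxy)phenyl]-3-(triisopropylsilyloxymethyl)-2,3-dihydro-1,4-benzodioxin-6-yl]-2-(triisopropylsilyloxymethyl)-2,3-dihydro-1,4-benzodioxin-6-yl]prop-2-enal | O=C/C=C/c1ccc2c(c1)O[C@@H](c1ccc3c(c1)O[C@@H](CO[Si](C(C)C)(C(C)C)C(C)C)[C@@H](c1ccc(OCC=C)c(OCC=C)c1)O3)[C@H](CO[Si](C(C)C)(C(C)C)C(C)C)O2 | intermediate
21 | (2E)-3-[(2S,3S)-3-[(2R,3S)-2-[3,4-bis(prop-2-en-1-yloxy)phenyl]-3-(hydroxymethyl)-2,3-dihydro-1,4-benzodioxin-6-yl]-2-(hydroxymethyl)-2,3-dihydro-1,4-benzodioxin-6-yl]prop-2-enal | O=C/C=C/c1ccc2c(c1)O[C@@H](c1ccc3c(c1)O[C@@H](CO)[C@@H](c1ccc(OCC=C)c(OCC=C)c1)O3)[C@H](CO)O2 | intermediate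
22 | CNP0302404.1, (2E)-3-[(2S,3S)-3-[(2R,3S)-2-(3,4-dihydroxyphenyl)-3-(hydroxymethyl)-2,3-dihydro-1,4-benzodioxin-6-yl]-2-(hydroxymethyl)-2,3-dihydro-1,4-benzodioxin-6-yl]prop-2-enal | O=C/C=C/c1ccc2c(c1)O[C@@H](c1ccc3c(c1)O[C@@H](CO)[C@@H](c1ccc(O)c(O)c1)O3)[C@H](CO)O2 | target

**Step count and risks**

Total: 16 steps. Longest linear sequence: 13 steps (steps 1–7 and 11–16, from L-tyrosine); the ring E fragment takes 3 steps (8–10) before the union.

Steps most likely to fail:

Step 7. Hydride loss from C7 is slowed by the bromine on ring C, so DDQ may instead couple phenoxyl radicals, oxidise the product a second time at its more activated C7–H, or allow 11 to tautomerise to the C7=C8 enol ether, which would erase C8. The fallback sets out from 1 and returns at 12, and brings the halogen in after ring closure. L-Tyrosine 1 is taken through the chemistry of steps 2 to 6 without step 1: diazotisation, through the diazonium carboxylate F1 and the α-lactone F2, should give (S)-4-hydroxyphenyllactic acid F3; BH3·THF then gives the diol F4, TBSCl the bis-silyl ether F5, the Mitsunobu reaction with 8 the aryl ether F6, and TBAF/AcOH the triol F7. DDQ then meets a more electron-rich 4-alkylphenol, which should pass through the para-quinone methide F8 to the bromine-free trans benzodioxane F9. NBS (1.0 equiv, i-Pr2NH cat., CH2Cl2, 0 °C) finally brominates ortho to the only free phenol, whose two ortho positions are equivalent while ring A is deactivated by its formyl group, and this gives 12.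

Step 11. Base-induced Payne rearrangement of the epoxy alcohol may run ahead of ring opening (attack then falls on C1), or the electron-rich benzylic epoxide may ionise and lose clean inversion. The fallback sets out from 16 and returns at 18. Silylation of 16 (TIPSCl, imidazole, DMF) gives the epoxy silyl ether F10, in which no alkoxide can form. The phenoxide of 12 (Cs2CO3, DMF, 60 °C) should open F10 at the benzylic carbon with inversion to give the mono-silylated alcohol F11, and TIPSCl/imidazole on the remaining primary hydroxyl at C9 gives 18.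

Step 13. Coupling of the hindered secondary alkoxide with the aryl bromide at copper may be slow, so that hydride transfer from the alkoxide to the aldehyde, protodebromination or silyl migration compete at 110 °C. The fallback sets out from 18 and returns at 19. Ring D is closed instead by palladium-catalysed C–O cross-coupling (Pd(OAc)2, 2-(di-tert-butylphosphino)-1,1'-binaphthyl, Cs2CO3, toluene, 70 °C). Here the aryl bromide adds oxidatively to zerovalent palladium and the bulky phosphine drives C–O reductive elimination at a lower temperature, again with retention at C8''. No compound outside the route is formed (F0).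

**Further compounds**

F1 | step 7 | diazonium carboxylate, (2S)-2-diazonio-3-(4-hydroxyphenyl)propanoate | N#[N+][C@@H](Cc1ccc(O)cc1)C(=O)[O-]
F2 | step 7 | α-lactone, (3R)-3-[(4-hydroxyphenyl)methyl]oxiran-2-one | O1[C@H](Cc2ccc(O)cc2)C1=O
F3 | step 7 | (2S)-2-hydroxy-3-(4-hydroxyphenyl)propanoic acid | O[C@@H](Cc1ccc(O)cc1)C(=O)O
F4 | step 7 | (2S)-3-(4-hydroxyphenyl)propane-1,2-diol | OC[C@@H](O)Cc1ccc(O)cc1
F5 | step 7 | (2S)-1-[4-(tert-butyldimethylsilyloxy)phenyl]-3-(tert-butyldimethylsilyloxy)propan-2-ol | CC(C)(C)[Si](C)(C)OC[C@@H](O)Cc1ccc(O[Si](C)(C)C(C)(C)C)cc1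
F6 | step 7 | 4-{[(2R)-1-[4-(tert-butyldimethylsilyloxy)phenyl]-3-(tert-butyldimethylsilyloxy)propan-2-yl]oxy}-3-hydroxybenzaldehyde | O=Cc1ccc(O[C@@H](CO[Si](C)(C)C(C)(C)C)Cc2ccc(O[Si](C)(C)C(C)(C)C)cc2)c(O)c1
F7 | step 7 | 3-hydroxy-4-{[(2R)-1-hydroxy-3-(4-hydroxyphenyl)propan-2-yl]oxy}benzaldehyde | O=Cc1ccc(O[C@@H](CO)Cc2ccc(O)cc2)c(O)c1
F8 | step 7 | para-quinone methide, 3-hydroxy-4-{[(2R)-1-hydroxy-3-(4-oxocyclohexa-2,5-dien-1-ylidene)propan-2-yl]oxy}benzaldehyde | O=Cc1ccc(O[C@@H](CO)C=C2C=CC(=O)C=C2)c(O)c1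
F9 | step 7 | (2S,3S)-2-(hydroxymethyl)-3-(4-hydroxyphenyl)-2,3-dihydro-1,4-benzodioxine-6-carbaldehyde | O=Cc1ccc2c(c1)O[C@@H](c1ccc(O)cc1)[C@H](CO)O2
F10 | step 11 | {[(2S,3S)-3-[3,4-bis(prop-2-en-1-yloxy)phenyl]oxiran-2-yl]methoxy}tri(propan-2-yl)silane | CC(C)[Si](C(C)C)(C(C)C)OC[C@@H]1O[C@H]1c1ccc(OCC=C)c(OCC=C)c1
F11 | step 11 | (2S,3S)-3-{4-[(1R,2S)-1-[3,4-bis(prop-2-en-1-yloxy)phenyl]-2-hydroxy-3-(triisopropylsilyloxy)propoxy]-3-bromophenyl}-2-(hydroxymethyl)-2,3-dihydro-1,4-benzodioxine-6-carbaldehyde | O=Cc1ccc2c(c1)O[C@@H](c1ccc(O[C@H](c3ccc(OCC=C)c(OCC=C)c3)[C@@H](O)CO[Si](C(C)C)(C(C)C)C(C)C)c(Br)c1)[C@H](CO)O2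
F0 | step 13 | none | none
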